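(The readings are simulated for substances that don't exist, and the scatter is random.)

Read the amber run at its last time, 10.0 min: Z stands at 56.7% and G at 14.3%, so Z is 0.662 of what has not become G. In the ochre run at 4.00 min that share reads 0.671, so you may carry it across concentrations.

all flasks: E 1.05 equiv

|  | Q | remark | time |
|---|---|---|---|
| ochre | 0.11 M | run made earlier |  |
| amber | 0.35 M | run made earlier |  |
| epsilon | 0.12 M |  | 30 min |
| beta | 0.40 M |  | 20 min |

- ochre (time / min: Z / %, G / %): 0.833: 46.9, 0.3; 1.33: 57.7, 0.9; 2.00: 63.1, 0.6; 4.00: 66.3, 1.2; 6.00: 64.9, 2.0; 10.0: 63.7, 6.8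
- amber (time / min: Z / %, G / %): 0.667: 42.1, 0; 2.00: 63.4, 0.5; 4.00: 63.4, 3.8; 5.00: 63.4, 5.6; 8.00: 58.9, 11.3; 10.0: 56.7, 14.3

(standard deviation of a reading: 0.5 percentage points)

* the flask that ends with the higher amount of Z, in percent of the Q charged, or "neither" when 2 percentage points or less lies between them (epsilon / beta / neither)
* final Z, as a percentage of the Q charged, in epsilon
* final Z, as a percentage of the Q charged, in beta

- the numbers in the tables scatter by 0.5 percentage points (one standard deviation)
- steps thought possible: Q <-> Z; E -> J; Z + J -> G; 2 J -> X
- where the amount of Q changes, what is given in equivalents or mol% on it follows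

G is harder, but in the amber run it climbs almost straight from 5.00 min on. Replace the curve by its mean: the mean slope per molar, the fraction of the charge turned into G each minute for each molar of Q, reads 0.0497 /M/min. At 10.0 min G reads 14.3% in the amber run against 6.8% in the ochre run, so in these two runs, with the same equivalents of E, the percentage is higher at the higher concentration.

My own reckoning multiplies this slope by concentration and time. That gives G of 17.9% in epsilon and 39.8% in beta. The share then leaves Z at 54.3% in epsilon and 39.8% in beta, so I expect more Z in epsilon.

The forecast said neither, with 48.5% for epsilon and 48% for beta: “The longer time offsets the lower concentration”.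

The flask gives epsilon: 52.8% in epsilon, 45.0% in beta.

    Q ⇌ Z (K = 2.00, k = 0.990 /min)
    E → J (k = 0.200 /min)
    Z + J → G (k = 0.140 /M/min)
    2 J → X (k = 0.0500 /M/min)

In epsilon the relaxation half-life of Q and Z, 0.467 min, is far shorter than the 30 min run, and at 3.45 min Z falls back 58 times faster than it goes on, which is a rapid pre-equilibrium. In beta the flask holds G of 32.1%, where my slope had put 39.8%, and with the flask's G the share gives Z of 44.9%.

In a neighbouring flask, epsilon with 0.20 M of Q, the slope gives G of 29.8% and the share gives Z of 46.5%. The computed flask holds 28.8% G and 47.3% Z.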